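All runs come from a simulation for an exercise; noise was put on by code.

The pitfall here is to reach for a mechanism before the plain count has been made.

all flasks: solid substrate 0.32 M

| charge | partner | free catalyst | temperature | remark | time |
|---|---|---|---|---|---|
| delta | 0.48 M | 15 mM | 10 °C | run made earlier |  |
| gamma | 0.48 M | 19 mM | 25 °C | run made earlier |  |
| zeta | 0.48 M | 28 mM | 10 °C | run made earlier |  |
| oak | 0.480 M | 25 mM | 15 °C |  | 1.5 h |
| elm | 0.480 M | 12 mM | 35 °C |  | 1.5 h |
| alder | 0.480 M | 25 mM | 35 °C |  | 1.5 h |
| maple | 0.480 M | 12 mM | 15 °C |  | 1.5 h |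

delta run (percent of the solid substrate charged)

| time / h | target / % | solid substrate / % |
|---|---|---|
| 0.250 | 3.4 | 68.9 |
| 0.667 | 9.8 | 37.5 |
| 1.00 | 12.9 | 23.6 |
| 1.50 | 19.8 | 6.5 |
| 3.00 | 36.4 | 0.7 |

gamma run (percent of the solid substrate charged)

| time / min | target / % | solid substrate / % |
|---|---|---|
| 6.00 | 1.6 | 88.0 |
| 10.0 | 6.8 | 76.9 |
| 20.0 | 14.4 | 54.6 |
| 40.0 | 27.4 | 14.7 |
| 80.0 | 47.2 | 0 |

zeta run (percent of the solid substrate charged)

| time / h | target / % | solid substrate / % |
|---|---|---|
| 0.500 | 14.0 | 43.5 |
| 1.00 | 28.9 | 10.4 |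
| 1.33 | 35.4 | 0.2 |
| 2.50 | 60.9 | 0 |
| 3.00 | 60.1 | 0.6 |

(each reading ± 1 percentage point)

- solid substrate is a solid; its amount is given per volume of the solution
- what was read earlier has a scatter of 1 percentage point, one standard deviation
- at the start none of the solid substrate is in solution
- what has only dissolved of solid substrate counts as not reacted

* ranking by amount of target, in percent of the solid substrate charged, from high to low, at 1.5 h (oak / elm / alder / maple)
* the amount of target, in percent of the solid substrate charged of the flask you put first, at 1.5 h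
* the amount of target, in percent of the solid substrate charged of the flask you put last, at 1.5 h

My count is the pace of a run: target read, in moles, per mole of catalyst charged and per hour, the turnover frequency. At 10 °C the delta run gives 2.75 h⁻¹ and the zeta run 3.30 h⁻¹. The gamma run, at 25 °C, gives 6.92 h⁻¹. Gamma's catalyst stands nearer delta's than zeta's, so I read the temperature from delta and gamma. Taking a constant factor per degree, the step from 10 °C to 15 °C is worth 1.36, though the two runs differ in catalyst as well. A first round, with delta's pace on both flasks, gives oak 43.9% and maple 21.1%.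

The weak link is delta's pace on oak. Zeta's pace is higher than delta's at the same temperature, so pace seems to rise with catalyst. I go round again, giving each flask the run nearest in catalyst. Oak's pace at 15 °C, the quantity I carry, becomes 4.49 h⁻¹, and maple's stays 3.74 h⁻¹. That yields 52.6% for oak and 21.1% for maple. Oak's number stands below the 60.9% at which zeta's target flattened, so I commit to both. The same count for alder reaches 180%, more than was charged. The line is broken there, and I rank neither flask at 35 °C by it.

The forecast says alder > oak > elm > maple, with 68% first and 19% last, and of its side loss it says: “This caps yield, more severely at low catalyst.” On maple I hold 21.1% against its 19%; at the top we differ, for it puts alder first and my count stands at 52.6% for oak.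

The flasks give oak > alder > elm > maple: oak 51.0%, alder 36.6%, elm 31.0%, maple 20.7%.

    catalyst intermediate B ⇌ catalyst intermediate C (K = 32.0, k = 0.120 s⁻¹, Ea = 78.0 kJ mol⁻¹, ΔH = −82.0 kJ mol⁻¹)
    starting material + free catalyst → catalyst intermediate A (k = 0.500 M⁻¹ s⁻¹, Ea = 39.0 kJ mol⁻¹)
    partner + catalyst intermediate A ⇌ catalyst intermediate B (K = 4.40 M⁻¹, k = 0.950 M⁻¹ s⁻¹, Ea = 42.0 kJ mol⁻¹, ΔH = −34.0 kJ mol⁻¹)
    solid substrate ⇌ starting material, rate k4*(cs4 - [starting material]) while solid is left; crystals form when [starting material] > cs4 (solubility = 0.210 M, k = 6.70 × 10⁻⁴ s⁻¹)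
    partner + target → over-reaction product (k = 0.0100 M⁻¹ s⁻¹, Ea = 76.0 kJ mol⁻¹)
    catalyst intermediate C → free catalyst + target (k = 0.0280 s⁻¹, Ea = 73.0 kJ mol⁻¹)
    (constants at 35 °C)

Read back, oak's pace is 4.36 h⁻¹ against my 4.49 h⁻¹. In alder at 1.50 h, partner stands at 0% of its charge, target at 36.6% and over-reaction product at 56.7%, and target still reads 36.6% at 15.0 h. A neighbour of oak charged with 0.54 M of solid substrate keeps oak's catalyst, temperature and time, so the pace 4.49 h⁻¹ spread over that larger charge gives 31.2%. That neighbour gives 31.7%.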